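**Strategy.** Everything rests on disconnecting, in the trimethylcyclohexene (ring A), the bond between the chain-bearing sp2 carbon and the quaternary CMe2 carbon. The butenolide (ring B) is finished first, on a vinyl iodide fragment, and a B-alkyl Suzuki coupling joins it to an open-chain fragment. The precursor of the key step is therefore acyclic at ring A: a tertiary methyl ether tethered by three CH2 groups to a tetrasubstituted vinylsilane. One operation (TiCl4) ionises the ether, closes ring A at its most hindered bond and, by loss of silicon from the former vinylsilane carbon, fixes the tetrasubstituted C=C beside the gem-dimethyl carbon. E and Z vinylsilanes converge.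

Key step: step 17

Remark on numbering: chain carbons are counted from the lactone carbonyl (C1) through the stereocentre (C4) to the ring A carbons C14 (chain-bearing), C15 (methyl-bearing) and C19 (CMe2).
Remark on the chemistry: the silylated C14=C15 double bond of 7–11 and 27–29 is carried as an E/Z mixture, and 5 and 6 are racemic. Neither element survives (steps 3 and 17), so no control is sought.

Step 1
Reactants: 1 6-methylhept-5-en-2-one
Product: 2 methoxy ketone 6-methoxy-6-methylheptan-2-one
Conditions: MeOH, H2SO4 (cat.), rt; aq. acid work-up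
Reagents that add atoms: methanol CO
Why: Acid-catalysed Markovnikov hydroalkoxylation of the trisubstituted alkene through its tertiary cation gives the tertiary methyl ether, and the ketone is returned from its dimethyl ketal on aqueous work-up.

Step 2
Reactants: 3 (1-bromoethenyl)trimethylsilane, 2 6-methoxy-6-methylheptan-2-one
Product: 5 tertiary allylic alcohol 7-methoxy-3,7-dimethyl-2-(trimethylsilyl)oct-1-en-3-ol (racemic), via alpha-silylvinyl Grignard reagent 4 (not isolated)
Conditions: Mg, THF, reflux; then 2, THF, −78 °C to 0 °C; aq. NH4Cl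
Reagents that add atoms: none
Why: Grignard addition of the alpha-silylvinyl reagent to the methyl ketone gives the tertiary allylic alcohol, whose new carbinol centre is racemic and is destroyed in step 3.

Step 3
Reactants: 5 7-methoxy-3,7-dimethyl-2-(trimethylsilyl)oct-1-en-3-ol
Product: 7 ester ethyl 9-methoxy-5,9-dimethyl-4-(trimethylsilyl)dec-4-enoate (E/Z mixture), via mixed ketene acetal 6 (not isolated)
Conditions: MeC(OEt)3, EtCO2H (cat.), 140 °C, EtOH distilled off
Reagents that add atoms: triethyl orthoacetate CCOC(C)(OCC)OCC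
Why: Johnson–Claisen rearrangement, in which orthoester exchange gives ketene acetal 6 and its [3,3]-shift moves the double bond onto the silicon-bearing carbon while delivering the two-carbon ester arm; the E/Z ratio is irrelevant because both isomers converge in step 17.

Step 4
Reactants: 7 ethyl 9-methoxy-5,9-dimethyl-4-(trimethylsilyl)dec-4-enoate
Product: 8 aldehyde 9-methoxy-5,9-dimethyl-4-(trimethylsilyl)dec-4-enal (E/Z mixture)
Conditions: i-Bu2AlH, CH2Cl2, −78 °C; aq. potassium sodium tartrate
Reagents that add atoms: none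
Why: Low-temperature half-reduction of the ester with i-Bu2AlH stops at the aluminium hemiacetal, which gives the aldehyde on work-up, while the ether and vinylsilane are inert.

Step 5
Reactants: 8 9-methoxy-5,9-dimethyl-4-(trimethylsilyl)dec-4-enal
Product: 9 alkyne (10-methoxy-6,10-dimethylundec-5-en-1-yn-5-yl)trimethylsilane (E/Z mixture)
Conditions: dimethyl (1-diazo-2-oxopropyl)phosphonate, K2CO3, MeOH, 0 °C to rt
Reagents that add atoms: dimethyl (1-diazo-2-oxopropyl)phosphonate CC(=O)C(=[N+]=[N-])P(=O)(OC)OC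
Why: Seyferth–Gilbert homologation with the Ohira–Bestmann reagent converts the aldehyde into the terminal alkyne under mild carbonate conditions that leave the vinylsilane and the tertiary ether untouched.

Step 6
Reactants: 9 (10-methoxy-6,10-dimethylundec-5-en-1-yn-5-yl)trimethylsilane
Product: 11 diene [(3E)-12-methoxy-4,8,12-trimethyltrideca-1,3,7-trien-7-yl]trimethylsilane (7E/Z mixture), via alkenyl(dimethyl)alane 10 (not isolated)
Conditions: Me3Al, Cp2ZrCl2 (0.2 equiv), CH2Cl2, 0 °C to rt; then CH2=CHBr, Pd(PPh3)4 (5 mol %), ZnCl2 (co-catalyst), THF, rt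
Reagents that add atoms: trimethylaluminium C[Al](C)C; vinyl bromide C=CBr
Why: Negishi zirconium-catalysed methylalumination adds Me and Al syn across the terminal alkyne with Al at the terminus, and palladium-catalysed coupling of alane 10 with vinyl bromide occurs with retention, which fixes the (E)-C10=C11 alkene.

Step 7
Reactants: 12 but-2-yne-1,4-diol
Product: 13 monosilyl ether 4-[(tert-butyldiphenylsilyl)oxy]but-2-yn-1-ol
Conditions: t-BuPh2SiCl, imidazole, THF, 0 °C (diol in excess)
Reagents that add atoms: tert-butyl(chloro)diphenylsilane CC(C)(C)[Si](Cl)(c1ccccc1)c1ccccc1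
Why: Statistical monosilylation of the symmetrical diol, used in excess, gives the mono-protected propargylic alcohol.

Step 8
Reactants: 13 4-[(tert-butyldiphenylsilyl)oxy]but-2-yn-1-ol
Product: 15 vinyl iodide (2Z)-4-[(tert-butyldiphenylsilyl)oxy]-3-iodobut-2-en-1-ol, via cyclic sodium alkenylaluminate 14 (not isolated)
Conditions: NaAlH2(OCH2CH2OMe)2, THF, 0 °C; then I2, −78 °C
Reagents that add atoms: iodine II
Why: Hydroxyl-directed trans-hydroalumination delivers hydride to the proximal and aluminium to the distal alkyne carbon (aluminate 14), and iodinolysis with retention gives the (Z)-vinyl iodide that later defines the C6=C7 geometry.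

Step 9
Reactants: 15 (2Z)-4-[(tert-butyldiphenylsilyl)oxy]-3-iodobut-2-en-1-ol
Product: 16 allylic bromide {[(2Z)-4-bromo-2-iodobut-2-en-1-yl]oxy}(tert-butyl)diphenylsilane
Conditions: CBr4, PPh3, CH2Cl2, 0 °C
Reagents that add atoms: carbon tetrabromide BrC(Br)(Br)Br
Why: Appel bromination converts the primary allylic alcohol into the bromide under neutral conditions without allylic transposition or loss of alkene geometry.

Step 10
Reactants: 17 2,2-dimethyl-1,3-dioxan-5-one, 18 (R)-1-amino-2-(methoxymethyl)pyrrolidine (RAMP)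
Product: 19 RAMP hydrazone of 2,2-dimethyl-1,3-dioxan-5-one
Conditions: benzene, 60 °C, 4 Å molecular sieves
Reagents that add atoms: none
Why: Condensation of the ketone with the chiral hydrazine gives the Enders hydrazone of the protected dihydroxyacetone.

Step 11
Reactants: 19 RAMP hydrazone of 2,2-dimethyl-1,3-dioxan-5-one, 16 {[(2Z)-4-bromo-2-iodobut-2-en-1-yl]oxy}(tert-butyl)diphenylsilane
Product: 21 alkylated hydrazone, the RAMP hydrazone of (4R)-4-{(2Z)-4-[(tert-butyldiphenylsilyl)oxy]-3-iodobut-2-en-1-yl}-2,2-dimethyl-1,3-dioxan-5-one, via lithium azaenolate 20 (not isolated)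
Conditions: t-BuLi (1.0 equiv), THF, −78 °C; then 16, −100 °C to −78 °C
Reagents that add atoms: none
Why: Enders hydrazone alkylation, in which the chelated lithium azaenolate 20 is alkylated by the reactive 2-iodoallylic bromide on the face left open by the methoxymethylpyrrolidine, setting the (R) centre (the SAMP series gives S); the base is consumed before the iodide is added, so no iodine–lithium exchange occurs.

Step 12
Reactants: 21 alkylated RAMP hydrazone
Product: 22 ketone (4R)-4-{(2Z)-4-[(tert-butyldiphenylsilyl)oxy]-3-iodobut-2-en-1-yl}-2,2-dimethyl-1,3-dioxan-5-one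
Conditions: sat. aq. oxalic acid, Et2O, rt
Reagents that add atoms: water O
Why: Mild two-phase hydrolysis of the hydrazone with oxalic acid frees the ketone without cleaving the acetonide or epimerising the alpha centre, and returns the auxiliary.

Step 13
Reactants: 22 (4R)-4-{(2Z)-4-[(tert-butyldiphenylsilyl)oxy]-3-iodobut-2-en-1-yl}-2,2-dimethyl-1,3-dioxan-5-one
Product: 23 dihydroxy ketone (3R,5Z)-7-[(tert-butyldiphenylsilyl)oxy]-1,3-dihydroxy-6-iodohept-5-en-2-one
Conditions: 1 M HCl, THF, 0 °C to rt
Reagents that add atoms: none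
Why: Acid-catalysed acetal hydrolysis releases the alpha,alpha'-dihydroxy ketone, while the primary TBDPS ether and the vinyl iodide tolerate dilute acid.

Step 14
Reactants: 23 (3R,5Z)-7-[(tert-butyldiphenylsilyl)oxy]-1,3-dihydroxy-6-iodohept-5-en-2-one
Product: 24 hydroxy ketone (3R,5Z)-1,7-bis[(tert-butyldiphenylsilyl)oxy]-3-hydroxy-6-iodohept-5-en-2-one
Conditions: t-BuPh2SiCl, imidazole, CH2Cl2, −20 °C to 0 °C
Reagents that add atoms: tert-butyl(chloro)diphenylsilane CC(C)(C)[Si](Cl)(c1ccccc1)c1ccccc1
Why: Silylation with the bulky chlorosilane is selective for the primary over the secondary hydroxyl, leaving the C4 hydroxyl free for lactone formation.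

Step 15
Reactants: 24 (3R,5Z)-1,7-bis[(tert-butyldiphenylsilyl)oxy]-3-hydroxy-6-iodohept-5-en-2-one
Product: 26 butenolide iodide (5R)-5-{(2Z)-4-[(tert-butyldiphenylsilyl)oxy]-3-iodobut-2-en-1-yl}-4-{[(tert-butyldiphenylsilyl)oxy]methyl}furan-2(5H)-one, via acyl ylide ester 25 (not isolated)
Conditions: Ph3P=C=C=O, toluene, 90 °C
Reagents that add atoms: (triphenylphosphoranylidene)ketene O=C=C=P(c1ccccc1)(c1ccccc1)c1ccccc1
Why: Bestmann ylide cascade, in which the secondary alcohol adds to the ketene to give acyl ylide 25 and intramolecular Wittig olefination of the adjacent ketone closes ring B with the silyloxymethyl group on C3; the (R) centre is not involved.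

Step 16
Reactants: 11 [(3E)-12-methoxy-4,8,12-trimethyltrideca-1,3,7-trien-7-yl]trimethylsilane, 26 butenolide iodide
Product: 28 open-chain precursor (5R)-5-[(2E,6E)-3-{[(tert-butyldiphenylsilyl)oxy]methyl}-15-methoxy-7,11,15-trimethyl-10-(trimethylsilyl)hexadeca-2,6,10-trien-1-yl]-4-{[(tert-butyldiphenylsilyl)oxy]methyl}furan-2(5H)-one (10E/Z mixture), via homoallylic trialkylborane 27 (not isolated)
Conditions: 9-BBN-H, THF, 0 °C to rt; then 26, Pd(dppf)Cl2 (5 mol %), AsPh3, K3PO4 (aq.), DMF, rt
Reagents that add atoms: none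
Why: 9-BBN-H adds to the terminal CH2 of the diene (the tri- and tetrasubstituted alkenes are inert), and B-alkyl Suzuki–Miyaura coupling of borane 27 with the vinyl iodide proceeds with retention to give the C6=C7 geometry of the target.

Step 17
Reactants: 28 open-chain precursor
Product: 30 (6E)-neomanoalide bis(tert-butyldiphenylsilyl) ether, via tertiary chloride 29 (not isolated)
Conditions: TiCl4 (3 equiv), 2,6-di-tert-butyl-4-methylpyridine, CH2Cl2, −78 °C; MeOH/NaHCO3 quench
Reagents that add atoms: none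
Why: Proposed new method: TiCl4 removes the methoxide of the tertiary ether (through the reversibly ionising tertiary chloride 29, as in tertiary ether/TiCl4 alkylations of allylsilanes) to give a tertiary carbenium ion under aprotic conditions, the hindered pyridine trapping stray protons so that the other alkenes, the silyl ethers and ring B are not touched; the cation then attacks the vinylsilane at its silicon-bearing carbon and Me3SiCl is lost. The closest known reaction type is the vinylsilane-terminated cation–olefin cyclisation, which has not been shown for a tertiary alkyl cation closing onto a fully substituted silicon-bearing alkene carbon. Ring A closes in the 6-endo-trig mode, the only one that puts the new cation beta to silicon on the tertiary methyl-bearing C15 (5-exo attack would give an alpha-silyl cation). No stereocentre is formed, the (R) centre of ring B is remote, and the E and Z vinylsilanes pass through the same cation to the same product. The step needs one double-bond position and a single ring closure: loss of silicon can only give the C14=C15 alkene (no proton-loss isomers), and a second closure by the C10=C11 alkene would have to build two adjacent fully substituted ring-fusion carbons next to C19, whereas desilylation relieves that strain.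

Step 18
Reactants: 30 (6E)-neomanoalide bis(tert-butyldiphenylsilyl) ether
Product: 31 (6E)-neomanoalide
Conditions: HF·pyridine, pyridine, THF, 0 °C to rt
Reagents that add atoms: none
Why: Fluoride-mediated cleavage of both primary silyl ethers under buffered, non-basic conditions leaves the butenolide stereocentre and all four alkenes untouched.

**Compound list**

1 | 6-methylhept-5-en-2-one | CC(=O)CCC=C(C)C | starting material
2 | 6-methoxy-6-methylheptan-2-one | CC(=O)CCCC(C)(C)OC | intermediate
3 | (1-bromoethenyl)trimethylsilane | C=C(Br)[Si](C)(C)C | starting material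
4 | [1-(trimethylsilyl)ethenyl]magnesium bromide | C=C([Mg]Br)[Si](C)(C)C | intermediate (not isolated)
5 | 7-methoxy-3,7-dimethyl-2-(trimethylsilyl)oct-1-en-3-ol (racemic) | C=C([Si](C)(C)C)C(C)(O)CCCC(C)(C)OC | intermediate
6 | 3-[(1-ethoxyethenyl)oxy]-7-methoxy-3,7-dimethyl-2-(trimethylsilyl)oct-1-ene (racemic mixed ketene acetal) | C=C(OCC)OC(C)(CCCC(C)(C)OC)C(=C)[Si](C)(C)C | intermediate (not isolated)
7 | ethyl 9-methoxy-5,9-dimethyl-4-(trimethylsilyl)dec-4-enoate (E/Z mixture) | CCOC(=O)CCC(=C(C)CCCC(C)(C)OC)[Si](C)(C)C | intermediate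
8 | 9-methoxy-5,9-dimethyl-4-(trimethylsilyl)dec-4-enal (E/Z mixture) | O=CCCC(=C(C)CCCC(C)(C)OC)[Si](C)(C)C | intermediate
9 | (10-methoxy-6,10-dimethylundec-5-en-1-yn-5-yl)trimethylsilane (E/Z mixture) | C#CCCC(=C(C)CCCC(C)(C)OC)[Si](C)(C)C | intermediate
10 | [(1E)-10-methoxy-2,6,10-trimethyl-5-(trimethylsilyl)undeca-1,5-dien-1-yl]dimethylalumane (5E/Z mixture) | C[Al](C)/C=C(\C)CCC(=C(C)CCCC(C)(C)OC)[Si](C)(C)C | intermediate (not isolated)
11 | [(3E)-12-methoxy-4,8,12-trimethyltrideca-1,3,7-trien-7-yl]trimethylsilane (7E/Z mixture) | C=C/C=C(\C)CCC(=C(C)CCCC(C)(C)OC)[Si](C)(C)C | intermediate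
12 | but-2-yne-1,4-diol | OCC#CCO | starting material
13 | 4-[(tert-butyldiphenylsilyl)oxy]but-2-yn-1-ol | OCC#CCO[Si](c1ccccc1)(c1ccccc1)C(C)(C)C | intermediate
14 | sodium 2,2-bis(2-methoxyethoxy)-3-{[(tert-butyldiphenylsilyl)oxy]methyl}-2,5-dihydro-1,2-oxaluminol-2-uide | [Na+].COCCO[Al-]1(OCCOC)OCC=C1CO[Si](c1ccccc1)(c1ccccc1)C(C)(C)C | intermediate (not isolated)
15 | (2Z)-4-[(tert-butyldiphenylsilyl)oxy]-3-iodobut-2-en-1-ol | OC/C=C(\I)CO[Si](c1ccccc1)(c1ccccc1)C(C)(C)C | intermediate
16 | {[(2Z)-4-bromo-2-iodobut-2-en-1-yl]oxy}(tert-butyl)diphenylsilane | BrC/C=C(\I)CO[Si](c1ccccc1)(c1ccccc1)C(C)(C)C | intermediate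
17 | 2,2-dimethyl-1,3-dioxan-5-one | CC1(C)OCC(=O)CO1 | starting material
18 | (R)-1-amino-2-(methoxymethyl)pyrrolidine (RAMP) | COC[C@H]1CCCN1N | starting material
19 | RAMP hydrazone of 2,2-dimethyl-1,3-dioxan-5-one | COC[C@H]1CCCN1N=C1COC(C)(C)OC1 | intermediate
20 | lithium azaenolate of hydrazone 19 | COC[C@H]1CCCN1N([Li])C1=COC(C)(C)OC1 | intermediate (not isolated)
21 | RAMP hydrazone of (4R)-4-{(2Z)-4-[(tert-butyldiphenylsilyl)oxy]-3-iodobut-2-en-1-yl}-2,2-dimethyl-1,3-dioxan-5-one | CC(C)(C)[Si](c1ccccc1)(c1ccccc1)OC/C(I)=C/C[C@H]1OC(C)(C)OCC1=NN1CCC[C@@H]1COC | intermediate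
22 | (4R)-4-{(2Z)-4-[(tert-butyldiphenylsilyl)oxy]-3-iodobut-2-en-1-yl}-2,2-dimethyl-1,3-dioxan-5-one | CC(C)(C)[Si](c1ccccc1)(c1ccccc1)OC/C(I)=C/C[C@H]1OC(C)(C)OCC1=O | intermediate
23 | (3R,5Z)-7-[(tert-butyldiphenylsilyl)oxy]-1,3-dihydroxy-6-iodohept-5-en-2-one | CC(C)(C)[Si](c1ccccc1)(c1ccccc1)OC/C(I)=C/C[C@@H](O)C(=O)CO | intermediate
24 | (3R,5Z)-1,7-bis[(tert-butyldiphenylsilyl)oxy]-3-hydroxy-6-iodohept-5-en-2-one | CC(C)(C)[Si](c1ccccc1)(c1ccccc1)OC/C(I)=C/C[C@@H](O)C(=O)CO[Si](c1ccccc1)(c1ccccc1)C(C)(C)C | intermediate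
25 | (triphenylphosphoranylidene)acetate ester of 24 at the C3 hydroxyl | CC(C)(C)[Si](c1ccccc1)(c1ccccc1)OC/C(I)=C/C[C@@H](OC(=O)C=P(c1ccccc1)(c1ccccc1)c1ccccc1)C(=O)CO[Si](c1ccccc1)(c1ccccc1)C(C)(C)C | intermediate (not isolated)
26 | (5R)-5-{(2Z)-4-[(tert-butyldiphenylsilyl)oxy]-3-iodobut-2-en-1-yl}-4-{[(tert-butyldiphenylsilyl)oxy]methyl}furan-2(5H)-one | CC(C)(C)[Si](c1ccccc1)(c1ccccc1)OC/C(I)=C/C[C@H]1OC(=O)C=C1CO[Si](c1ccccc1)(c1ccccc1)C(C)(C)C | intermediate
27 | 9-[(3E)-12-methoxy-4,8,12-trimethyl-7-(trimethylsilyl)trideca-3,7-dien-1-yl]-9-borabicyclo[3.3.1]nonane (7E/Z mixture) | C1CC2CCCC(C1)B2CC/C=C(\C)CCC(=C(C)CCCC(C)(C)OC)[Si](C)(C)C | intermediate (not isolated)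
28 | (5R)-5-[(2E,6E)-3-{[(tert-butyldiphenylsilyl)oxy]methyl}-15-methoxy-7,11,15-trimethyl-10-(trimethylsilyl)hexadeca-2,6,10-trien-1-yl]-4-{[(tert-butyldiphenylsilyl)oxy]methyl}furan-2(5H)-one (10E/Z mixture) | COC(C)(C)CCCC(C)=C([Si](C)(C)C)CC/C(C)=C/CC/C(=C\C[C@H]1OC(=O)C=C1CO[Si](c1ccccc1)(c1ccccc1)C(C)(C)C)CO[Si](c1ccccc1)(c1ccccc1)C(C)(C)C | intermediate
29 | tertiary chloride, the 15-chloro analogue of 28 (Cl in place of OMe) | CC(C)(Cl)CCCC(C)=C([Si](C)(C)C)CC/C(C)=C/CC/C(=C\C[C@H]1OC(=O)C=C1CO[Si](c1ccccc1)(c1ccccc1)C(C)(C)C)CO[Si](c1ccccc1)(c1ccccc1)C(C)(C)C | intermediate (not isolated)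
30 | (6E)-neomanoalide bis(tert-butyldiphenylsilyl) ether | CC1=C(CC/C(C)=C/CC/C(=C\C[C@H]2OC(=O)C=C2CO[Si](c3ccccc3)(c3ccccc3)C(C)(C)C)CO[Si](c3ccccc3)(c3ccccc3)C(C)(C)C)C(C)(C)CCC1 | intermediate
31 | (6E)-neomanoalide | CC1=C(CC/C(C)=C/CC/C(=C\C[C@H]2OC(=O)C=C2CO)CO)C(C)(C)CCC1 | target

**Step count.** Total: 18 steps. Longest linear sequence: 11 steps (12 → 13 → 15 → 16 → 21 → 22 → 23 → 24 → 26 → 28 → 30 → 31, steps 7–9 and 11–18).

**Steps most likely to fail**

1. Step 17. What may go wrong: the ring cation is captured by the C10=C11 alkene before silicon is lost (a second ring closure), or the tertiary cation loses a proton faster than it forms the congested C14–C19 bond. The fallback uses known chemistry only and gives up the late closure of ring A by taking that ring from a commercial cyclohexene; it sets out from butenolide iodide 26 and comes back at 30. The kinetic enolate of dihydro-β-ionone F1 (LiN(i-Pr)2, THF, −78 °C) is trapped with ClP(O)(OEt)2 to give enol phosphate F2, which a second portion of LiN(i-Pr)2 eliminates to terminal alkyne F3. Methylalumination (Me3Al, Cp2ZrCl2) gives alkenylalane F4, and palladium-catalysed coupling with vinyl bromide as in step 6 gives diene F5. Hydroboration with 9-BBN-H gives borane F6, which is coupled with 26 under the conditions of step 16 to give 30; step 18 then follows unchanged.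

2. Step 16. What may go wrong: hydroboration of the conjugated diene is not confined to the terminal carbon (allylic borane formation or double hydroboration), or the aqueous phosphate base epimerises or opens the butenolide during coupling. The fallback is a base-free Negishi coupling; it sets out from alkyne 9 and comes back at 28. Alane 10, made from 9 as in step 6, is converted with n-BuLi into lithium alanate F7, which opens ethylene oxide to give homoallylic alcohol F8 with retention of the (E)-alkene. I2, PPh3 and imidazole give iodide F9; zinc dust with LiCl in THF gives alkylzinc iodide F10. Coupling of F10 with 26 (Pd(dppf)Cl2, THF, rt) under neutral conditions gives 28.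

3. Step 3. What may go wrong: acid-promoted dehydration of the hindered tertiary allylic alcohol at 140 °C, or failure of orthoester exchange at the crowded carbinol. The fallback replaces the sigmatropic step by an allylic alkylation; it sets out from alcohol 5 and comes back at aldehyde 8. Acetylation (Ac2O, DMAP, Et3N, CH2Cl2, 40 °C) gives tertiary allylic acetate F11. Tsuji–Trost alkylation with NaCH(CO2Me)2 and Pd(PPh3)4 in THF attacks the unsubstituted terminus of the 2-silyl allyl complex and gives malonate F12, already with the tetrasubstituted vinylsilane. Krapcho demethoxycarbonylation (NaCl, wet DMSO, 150 °C) gives methyl ester F13, and i-Bu2AlH at −78 °C, as in step 4, gives 8.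

**Further compounds**

F1 | step 17 | dihydro-β-ionone, 4-(2,6,6-trimethylcyclohex-1-en-1-yl)butan-2-one | CC(=O)CCC1=C(C)CCCC1(C)C
F2 | step 17 | diethyl 4-(2,6,6-trimethylcyclohex-1-en-1-yl)but-1-en-2-yl phosphate | C=C(OP(=O)(OCC)OCC)CCC1=C(C)CCCC1(C)C
F3 | step 17 | 2-(but-3-yn-1-yl)-1,3,3-trimethylcyclohex-1-ene | C#CCCC1=C(C)CCCC1(C)C
F4 | step 17 | dimethyl[(1E)-2-methyl-4-(2,6,6-trimethylcyclohex-1-en-1-yl)but-1-en-1-yl]alumane | C[Al](C)/C=C(\C)CCC1=C(C)CCCC1(C)C
F5 | step 17 | 1,3,3-trimethyl-2-[(3E)-3-methylhexa-3,5-dien-1-yl]cyclohex-1-ene | C=C/C=C(\C)CCC1=C(C)CCCC1(C)C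
F6 | step 17 | 9-[(3E)-4-methyl-6-(2,6,6-trimethylcyclohex-1-en-1-yl)hex-3-en-1-yl]-9-borabicyclo[3.3.1]nonane | C1CC2CCCC(C1)B2CC/C=C(\C)CCC1=C(C)CCCC1(C)C
F7 | step 16 | lithium butyl(dimethyl)[(1E)-10-methoxy-2,6,10-trimethyl-5-(trimethylsilyl)undeca-1,5-dien-1-yl]alanate | [Li+].CCCC[Al-](C)(C)/C=C(\C)CCC(=C(C)CCCC(C)(C)OC)[Si](C)(C)C
F8 | step 16 | (3E)-12-methoxy-4,8,12-trimethyl-7-(trimethylsilyl)trideca-3,7-dien-1-ol | OCC/C=C(\C)CCC(=C(C)CCCC(C)(C)OC)[Si](C)(C)C
F9 | step 16 | [(3E)-1-iodo-12-methoxy-4,8,12-trimethyltrideca-3,7-dien-7-yl]trimethylsilane | ICC/C=C(\C)CCC(=C(C)CCCC(C)(C)OC)[Si](C)(C)C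
F10 | step 16 | [(3E)-12-methoxy-4,8,12-trimethyl-7-(trimethylsilyl)trideca-3,7-dien-1-yl]zinc iodide | I[Zn]CC/C=C(\C)CCC(=C(C)CCCC(C)(C)OC)[Si](C)(C)C
F11 | step 3 | 7-methoxy-3,7-dimethyl-2-(trimethylsilyl)oct-1-en-3-yl acetate | CC(=O)OC(C)(CCCC(C)(C)OC)C(=C)[Si](C)(C)C
F12 | step 3 | dimethyl 2-[7-methoxy-3,7-dimethyl-2-(trimethylsilyl)oct-2-en-1-yl]propanedioate | COC(=O)C(CC(=C(C)CCCC(C)(C)OC)[Si](C)(C)C)C(=O)OC
F13 | step 3 | methyl 9-methoxy-5,9-dimethyl-4-(trimethylsilyl)dec-4-enoate | COC(=O)CCC(=C(C)CCCC(C)(C)OC)[Si](C)(C)C
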